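**Strategy.** Everything rests on closing ring A onto a carvone-derived ring B through the C3–C4 bond (labdane numbering). The key step exploits the quaternary, gem-dimethyl C4 of ring A beside ring-fusion carbon C5: it is a masked isopropenyl group, and C3 is the CH2 terminus of an acrylate arm on C10. Two enolate alkylations of (S)-carvone set this arm cis and the C10 methyl trans to the isopropenyl group. One hydrogen-atom-transfer step then makes the tertiary C4 radical, which closes ring A on C3 and gives the quaternary centre and the cis ring fusion at once; the temporary C2 ester is removed later. Wharton transposition, directed SN2′ coupling of the C11–C15 chain, hydration and acetylation complete the route.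

Key step: step 3

Remark on the structure: the target SMILES describes a cis-fused decalin (H-5 and the C10 methyl on the same face; 5R,8R,9R,10S,13S), and this is the compound made. Labdane numbering is used throughout; β is the face of ring B that carries the C10 methyl, so ring A (C1, C4) is attached on the α face.
Assumption: (R)-methyl hydrogen 3-methylglutarate is taken as a commercial single enantiomer.

**Step 1**
Reactants: 1 (S)-carvone; 2 methyl 2-(bromomethyl)acrylate
Product: 4 6-[2-(methoxycarbonyl)allyl]carvone (C6 epimers; arm mainly trans to isopropenyl), via lithium enolate 3 (not isolated)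
Conditions: LDA, THF, −78 °C; then 2, −78 → −40 °C
Reagents that add atoms: none
Why: Kinetic deprotonation gives the cross-conjugated α′-enolate, which is allylated by the bromomethylacrylate (enolate alkylation); the new centre forms as an epimer mixture that converges in step 2.

**Step 2**
Reactants: 4 6-[2-(methoxycarbonyl)allyl]carvone
Product: 6 6-methyl-6-[2-(methoxycarbonyl)allyl]carvone (methyl trans and acrylate arm cis to isopropenyl), via lithium enolate 5 (not isolated)
Conditions: LDA, THF, −78 °C; then MeI, −78 → −20 °C
Reagents that add atoms: iodomethane, CI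
Why: Kinetic α′-re-enolisation erases the C6 centre and methyl iodide should enter the enolate face anti to the neighbouring isopropenyl group (diastereoselective enolate alkylation), which leaves the acrylate arm cis to it as a cis ring fusion requires.

**Step 3**
Reactants: 6 6-methyl-6-[2-(methoxycarbonyl)allyl]carvone
Product: 7 cis-decalin enone ester (C9 ketone; C7=C8; CO2Me on C2 as both epimers; H-5 and CH3-10 β)
Conditions: Fe(acac)3 (30 mol %), PhSiH3, EtOH/(CH2OH)2, 60 °C, 0.02 M
Reagents that add atoms: none
Why: An iron hydride formed from Fe(acac)3 and PhSiH3 should transfer a hydrogen atom to the terminal CH2 of the electron-rich isopropenyl group to give the tertiary C4 radical, which adds to the unsubstituted acrylate terminus C3; the α-ester radical at C2 is then reduced by divalent iron and protonated by ethanol. The closest known reaction type is the iron-hydride (MHAT) reductive olefin coupling, used here intramolecularly as a Giese cyclisation. Ring A closes in the 6-endo-trig mode, because the acceptor is 2-substituted and only its CH2 terminus is both electrophilic and unhindered, which disfavours the 5-exo path. C4 becomes quaternary but is not stereogenic, the cis ring fusion follows from the cis arms fixed at C5 and C10 in 6, and the uncontrolled C2 centre is erased in step 5. The step needs hydrogen-atom transfer to the isopropenyl group and not to the enone or acrylate, which their electron-poor character secures, and high dilution to keep the tertiary radical from simple reduction.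

**Step 4**
Reactants: 7 cis-decalin enone ester
Product: 9 7β,8β-epoxy-9-oxo acid (CO2H on C2 as both epimers), via epoxy ester 8 (not isolated)
Conditions: 30% H2O2, LiOH·H2O, THF/MeOH/H2O, 0 °C → rt; then 1 M HCl
Reagents that add atoms: hydrogen peroxide, OO; lithium hydroxide, [Li+].[OH-]
Why: Hydroperoxide should add to C7 from the β face, anti to the α-oriented C4 on C5 as in carvone, and close the 7β,8β-epoxide (Weitz–Scheffer epoxidation), while the same basic medium saponifies the unhindered C2 methyl ester.

**Step 5**
Reactants: 9 7β,8β-epoxy-9-oxo acid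
Product: 11 7β,8β-epoxy ketone, via Barton ester 10 (not isolated)
Conditions: N-hydroxypyridine-2-thione, DCC, DMAP (cat.), CH2Cl2, rt, dark; then t-BuSH, hν (visible), rt
Reagents that add atoms: none
Why: Barton decarboxylation: the thiohydroxamate ester should fragment to the secondary C2 radical, which takes a hydrogen atom from the thiol, so the activating group of the key step leaves without trace and both C2 epimers converge.

**Step 6**
Reactants: 11 7β,8β-epoxy ketone
Product: 13 7β-allylic alcohol (C8=C9), via epoxy hydrazone 12 (not isolated)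
Conditions: N2H4·H2O, AcOH (cat.), i-PrOH, rt → 50 °C
Reagents that add atoms: none
Why: Wharton transposition: the epoxy hydrazone should fragment with loss of N2 to the C8=C9 alkene and the C7 alcohol, and since the C7–O bond is never broken the 7β configuration from step 4 is kept.

**Step 7**
Reactants: 13 7β-allylic alcohol
Product: 14 7β-[2-(diphenylphosphanyl)benzoate] of 13
Conditions: 2-(diphenylphosphanyl)benzoic acid, DCC, DMAP (cat.), CH2Cl2, rt
Reagents that add atoms: 2-(diphenylphosphanyl)benzoic acid, OC(=O)c1ccccc1P(c1ccccc1)c1ccccc1
Why: Steglich esterification installs the phosphane-bearing benzoate as a directing leaving group with retention at C7.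

**Step 8**
Reactants: 15 (R)-methyl hydrogen 3-methylglutarate
Product: 17 (S)-4-methyltetrahydro-2H-pyran-2-one, via hydroxy acid 16 (not isolated)
Conditions: LiBH4, THF, 0 °C → rt; then 2 M HCl, rt
Reagents that add atoms: none
Why: LiBH4 reduces the ester but not the lithium carboxylate (chemoselective hydride reduction) and acid then lactonises the δ-hydroxy acid; the stereocentre is not touched.

**Step 9**
Reactants: 17 (S)-4-methyltetrahydro-2H-pyran-2-one
Product: 18 methyl (R)-5-bromo-3-methylpentanoate
Conditions: HBr (gas), MeOH, 0 °C → rt
Reagents that add atoms: hydrogen bromide, Br; methanol, CO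
Why: Acid-mediated lactone opening by bromide with Fischer esterification gives the ω-bromo ester, as known for simple γ- and δ-lactones; the stereocentre is not touched.

**Step 10**
Reactants: 14 7β-[2-(diphenylphosphanyl)benzoate]; 18 methyl (R)-5-bromo-3-methylpentanoate
Product: 20 methyl (13S)-5β-labd-7-en-15-oate (side chain 9β; H-9 α), via alkylzinc bromide 19 (not isolated)
Conditions: 18, Zn dust, LiCl, THF, 50 °C; then 14, CuBr·SMe2 (20 mol %), THF/Et2O, 0 °C → rt
Reagents that add atoms: none
Why: Zinc insertion gives an ester-tolerant alkylzinc, and the copper held by the ortho-phosphane should deliver the alkyl group to C9 on the face of the leaving group (phosphane-directed syn-SN2′ allylic substitution), which sets the 9β side chain and moves the alkene to C7=C8.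

**Step 11**
Reactants: 20 methyl (13S)-5β-labd-7-en-15-oate
Product: 21 methyl 8α-hydroxy-5β-labdan-15-oate (CH3-8 β)
Conditions: Co(acac)2 (20 mol %), PhSiH3, O2 (1 atm), THF/i-PrOH, rt
Reagents that add atoms: dioxygen, O=O
Why: Mukaiyama hydration: hydrogen-atom transfer to C7 gives the tertiary C8 radical, which O2 should trap from the α face, anti to the vicinal 9β side chain and away from the C10 methyl, to give the 8α-alcohol.

**Step 12**
Reactants: 21 methyl 8α-hydroxy-5β-labdan-15-oate
Product: 22 methyl 8α-acetoxy-5β-labdan-15-oate
Conditions: Ac2O, Et3N, DMAP (cat.), CH2Cl2, 40 °C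
Reagents that add atoms: acetic anhydride, CC(=O)OC(C)=O
Why: DMAP-catalysed acylation acetylates the tertiary alcohol with retention at C8.

**Step 13**
Reactants: 22 methyl 8α-acetoxy-5β-labdan-15-oate
Product: 23 8α-acetoxy-5β-labdan-15-oic acid (target)
Conditions: LiOH·H2O, THF/MeOH/H2O, 0 °C → rt; then 1 M HCl
Reagents that add atoms: lithium hydroxide, [Li+].[OH-]
Why: Saponification of the unhindered side-chain methyl ester should be much faster than that of the hindered tertiary acetate, so controlled hydrolysis frees the acid.

**Compound list**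
1 | (S)-(+)-carvone | CC1=CC[C@@H](CC1=O)C(C)=C | starting material
2 | methyl 2-(bromomethyl)acrylate | C=C(CBr)C(=O)OC | starting material
3 | lithium α′-enolate of 1 (cross-conjugated) | CC1=CC[C@H](C(C)=C)C=C1[O-].[Li+] | intermediate (not isolated)
4 | 6-[2-(methoxycarbonyl)allyl]carvone, C6 epimers (major shown: arm trans to isopropenyl) | CC1=CC[C@H](C(C)=C)[C@@H](CC(=C)C(=O)OC)C1=O | intermediate
5 | lithium enolate of 4 | CC1=CC[C@H](C(C)=C)C(CC(=C)C(=O)OC)=C1[O-].[Li+] | intermediate (not isolated)
6 | 6-methyl-6-[2-(methoxycarbonyl)allyl]carvone, methyl trans and acrylate arm cis to the isopropenyl group | CC1=CC[C@H](C(C)=C)[C@](C)(CC(=C)C(=O)OC)C1=O | intermediate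
7 | cis-decalin enone ester: C9 ketone, C7=C8, methyls on C4 (two), C8, C10, CO2Me on C2 (both epimers), H-5 and CH3-10 β | CC1=CC[C@@H]2C(C)(C)CC(C(=O)OC)C[C@]2(C)C1=O | intermediate
8 | 7β,8β-epoxide of 7 | C[C@]12O[C@H]1C[C@@H]3C(C)(C)CC(C(=O)OC)C[C@]3(C)C2=O | intermediate (not isolated)
9 | 7β,8β-epoxy-9-oxo acid (CO2H on C2, both epimers) | C[C@]12O[C@H]1C[C@@H]3C(C)(C)CC(C(=O)O)C[C@]3(C)C2=O | intermediate
10 | Barton ester (2-thioxopyridin-1-yl ester) of 9 | C[C@]12O[C@H]1C[C@@H]3C(C)(C)CC(C(=O)On4ccccc4=S)C[C@]3(C)C2=O | intermediate (not isolated)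
11 | 7β,8β-epoxy ketone (cis-decalin, C9 ketone, no C2 substituent) | C[C@]12O[C@H]1C[C@@H]3C(C)(C)CCC[C@]3(C)C2=O | intermediate
12 | hydrazone of 11 | C[C@]12O[C@H]1C[C@@H]3C(C)(C)CCC[C@]3(C)C2=NN | intermediate (not isolated)
13 | 7β-allylic alcohol with C8=C9 (cis-decalin, H-5 and CH3-10 β) | O[C@H]1C[C@@H]2C(C)(C)CCC[C@]2(C)C=C1C | intermediate
14 | 7β-[2-(diphenylphosphanyl)benzoate] of 13 | O=C(O[C@H]1C[C@@H]2C(C)(C)CCC[C@]2(C)C=C1C)c1ccccc1P(c1ccccc1)c1ccccc1 | intermediate
15 | (R)-methyl hydrogen 3-methylglutarate | COC(=O)C[C@H](C)CC(=O)O | starting material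
16 | (S)-5-hydroxy-3-methylpentanoic acid | OCC[C@H](C)CC(=O)O | intermediate (not isolated)
17 | (S)-4-methyltetrahydro-2H-pyran-2-one | C[C@H]1CCOC(=O)C1 | intermediate
18 | methyl (R)-5-bromo-3-methylpentanoate | BrCC[C@H](C)CC(=O)OC | intermediate
19 | [(R)-5-methoxy-3-methyl-5-oxopentyl]zinc bromide | Br[Zn]CC[C@H](C)CC(=O)OC | intermediate (not isolated)
20 | methyl (13S)-5β-labd-7-en-15-oate (9β side chain, H-9 α) | CC1=CC[C@@H]2C(C)(C)CCC[C@]2(C)[C@H]1CC[C@H](C)CC(=O)OC | intermediate
21 | methyl (13S)-8α-hydroxy-5β-labdan-15-oate | O[C@]1(C)CC[C@@H]2C(C)(C)CCC[C@]2(C)[C@H]1CC[C@H](C)CC(=O)OC | intermediate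
22 | methyl (13S)-8α-acetoxy-5β-labdan-15-oate | CC(=O)O[C@]1(C)CC[C@@H]2C(C)(C)CCC[C@]2(C)[C@H]1CC[C@H](C)CC(=O)OC | intermediate
23 | (3S)-5-[(1R,2R,4aR,8aS)-2-acetoxy-2,5,5,8a-tetramethyldecahydronaphthalen-1-yl]-3-methylpentanoic acid | CC(=O)O[C@]1(C)CC[C@@H]2C(C)(C)CCC[C@]2(C)[C@H]1CC[C@H](C)CC(=O)O | target

**Step count.** Total: 13 steps. Longest linear sequence: 11 steps (steps 1–7 and 10–13).

**Steps most likely to fail**

Step 10. The γ-attack at C9 lies next to the quaternary C10 and may be slow, so direct substitution at C7 or loss of the directed syn delivery could compete. The fallback sets out from 13 and returns at 20. Johnson–Claisen rearrangement of 13 (MeC(OEt)3, EtCO2H cat., 140 °C) transfers a two-carbon unit suprafacially from the 7β oxygen to C9 and gives ethyl ester F1. LiAlH4 reduces it to primary alcohol F2, and CBr4/PPh3 gives bromide F3. Magnesium gives Grignard reagent F4, which adds to methyl (E)-crotonate under CuBr·SMe2 and a Josiphos-type ligand (t-BuOMe, −75 °C; catalytic asymmetric conjugate addition), with the ligand enantiomer chosen to set the (13S) centre, giving 20.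

Step 6. Hydrazone formation at C9, which is flanked by two fully substituted carbons, may be too slow, and hydrazine may then open the epoxide. The fallback sets out from 11 and returns at 13. NaBH4 reduces the ketone to epoxy alcohol F5, and O-phenyl chlorothionoformate with pyridine/DMAP gives thionocarbonate F6. Bu3SnH/AIBN then generates the C9 radical, which opens the epoxide by β-scission of the C8–O bond; the resulting C7 alkoxy radical is reduced to 13 with the C7–O bond untouched (radical epoxide fragmentation).

Step 11. The planar C8 radical may be trapped by O2 from the β face or with poor facial selectivity, giving the C8 epimer. The fallback sets out from 20 and returns at 21. NBS in aqueous THF forms the bromonium ion on the more accessible face and water opens it anti at the tertiary C8, so oxygen arrives on the face opposite to that favoured by a small reagent; this gives bromohydrin F7. Bu3SnH/AIBN then removes the bromine to give 21 (halohydrin formation followed by radical dehalogenation).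

**Further compounds**
F1 | step 10 | ethyl (5β-15,16-dinor... C9β)-acetate: ethyl 2-[9β-substituted 4,4,8,10-tetramethyl-cis-decal-7-en-9-yl]acetate | CC1=CC[C@@H]2C(C)(C)CCC[C@]2(C)[C@H]1CC(=O)OCC
F2 | step 10 | corresponding 2-(decal-7-en-9-yl)ethanol | CC1=CC[C@@H]2C(C)(C)CCC[C@]2(C)[C@H]1CCO
F3 | step 10 | corresponding 2-(decal-7-en-9-yl)ethyl bromide | CC1=CC[C@@H]2C(C)(C)CCC[C@]2(C)[C@H]1CCBr
F4 | step 10 | corresponding 2-(decal-7-en-9-yl)ethylmagnesium bromide | CC1=CC[C@@H]2C(C)(C)CCC[C@]2(C)[C@H]1CC[Mg]Br
F5 | step 6 | 7β,8β-epoxy-9-ol (C9 configuration not defined) | C[C@]12O[C@H]1C[C@@H]3C(C)(C)CCC[C@]3(C)C2O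
F6 | step 6 | O-phenyl thionocarbonate of F5 | C[C@]12O[C@H]1C[C@@H]3C(C)(C)CCC[C@]3(C)C2OC(=S)Oc4ccccc4
F7 | step 11 | methyl (13S)-7β-bromo-8α-hydroxy-5β-labdan-15-oate | O[C@]1(C)[C@@H](Br)C[C@@H]2C(C)(C)CCC[C@]2(C)[C@H]1CC[C@H](C)CC(=O)OC
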